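The route disconnects ring B at C9–C10 (and ring A at C4–C5; labdane numbering). One epoxide-initiated cation–olefin bicyclization closes both rings: it exploits the 3-hydroxy-4-(hydroxymethyl) pattern of ring A as an epoxy-alcohol retron and the C8=C17 exocyclic methylene adjacent to C9 of ring B as an allylsilane retron, and sets C5, C9 and the quaternary C10 from alkene geometry while C3 and C4 come from a Sharpless epoxide. The precursor is an acyclic diene carrying a Z-derived 2,3-epoxy silyl ether, a C8 allylsilane and the finished butenolide. The equatorial C7 hydroxyl is added afterwards by allylic oxidation and ketone reduction.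

Key step: step 10

Remark: carbons carry labdane numbers throughout, also in acyclic intermediates (C19 = CH2O on C4, C20 = CH3 on C10, C17 = exocyclic CH2 on C8); 4-pentynal and 3-bromofuran-2(5H)-one are taken as purchased.

Step 1
Reactants: 1 4-pentynal; 2 isopropenylmagnesium bromide
Product: 3 (±)-2-methylhept-1-en-6-yn-3-ol
Conditions: THF, −78 → 0 °C; then H2O
Reagents that add atoms: isopropenylmagnesium bromide, CC(=C)[Mg]Br
Why: Grignard 1,2-addition to the aldehyde at −78 °C is much faster than deprotonation of the alkyne C–H; the new carbinol centre (future C5) is racemic and is erased in step 2.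

Step 2
Reactants: 3 (±)-2-methylhept-1-en-6-yn-3-ol; 4 triethyl orthoacetate
Product: 6 ethyl (4E)-4-methylnon-4-en-8-ynoate, via ketene acetal 5 (not isolated)
Conditions: MeC(OEt)3 (excess), EtCO2H (cat.), 140 °C, ethanol distilled off
Reagents that add atoms: triethyl orthoacetate, CC(OCC)(OCC)OCC
Why: Johnson–Claisen (orthoester) rearrangement: ketene acetal 5 rearranges through a chair with the homopropargylic chain on C5 equatorial, so the C1–C2 bond and the E-configured C5=C10 alkene should form together with high selectivity.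

Step 3
Reactants: 6 ethyl (4E)-4-methylnon-4-en-8-ynoate
Product: 7 (4E)-4-methylnon-4-en-8-ynal
Conditions: i-Bu2AlH (1.05 equiv), CH2Cl2, −78 °C; aq. potassium sodium tartrate
Reagents that add atoms: none
Why: Ester reduction with i-Bu2AlH at −78 °C stops at the tetrahedral aluminium hemiacetal, which gives the aldehyde only on work-up, and the terminal alkyne is not hydroaluminated at this temperature.

Step 4
Reactants: 7 (4E)-4-methylnon-4-en-8-ynal; 8 ethyl 2-[bis(2,2,2-trifluoroethoxy)phosphoryl]propanoate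
Product: 9 ethyl (2Z,6E)-2,6-dimethylundeca-2,6-dien-10-ynoate
Conditions: KN(SiMe3)2, 18-crown-6, THF, −78 °C
Reagents that add atoms: ethyl 2-[bis(2,2,2-trifluoroethoxy)phosphoryl]propanoate, CCOC(=O)C(C)P(=O)(OCC(F)(F)F)OCC(F)(F)F
Why: Still–Gennari variant of the Horner–Wadsworth–Emmons olefination: the bis(trifluoroethyl) phosphonate under dissociating conditions eliminates from the kinetic adduct and should give the Z-enoate (ester cis to the chain), the geometry that later makes C19 axial on C4.

Step 5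
Reactants: 9 ethyl (2Z,6E)-2,6-dimethylundeca-2,6-dien-10-ynoate; 10 (trimethylsilyl)methylmagnesium chloride; 11 vinyl bromide
Product: 14 ethyl (2Z,6E,10Z)-2,6-dimethyl-10-[(trimethylsilyl)methyl]trideca-2,6,10,12-tetraenoate, via alkenylcopper 12 (not isolated), via alkenylzinc bromide 13 (not isolated)
Conditions: CuBr·SMe2 (1 equiv to 10), Et2O/Me2S, −40 → −10 °C; then ZnBr2, Pd(PPh3)4 (5 mol%), THF, −10 → 20 °C
Reagents that add atoms: (trimethylsilyl)methylmagnesium chloride, C[Si](C)(C)C[Mg]Cl; vinyl bromide, C=CBr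
Why: Carbocupration of the terminal alkyne by Me3SiCH2Cu·MgBrCl is a syn addition with copper on the terminal carbon (C9), which fixes the C8=C9 geometry (CH2SiMe3 cis to the C9 substituent), and transmetalation to zinc followed by Pd-catalysed Negishi coupling with vinyl bromide replaces the metal with retention while the soft organocopper leaves the conjugated ester alone.

Step 6
Reactants: 14 ethyl (2Z,6E,10Z)-2,6-dimethyl-10-[(trimethylsilyl)methyl]trideca-2,6,10,12-tetraenoate
Product: 15 (2Z,6E,10Z)-2,6-dimethyl-10-[(trimethylsilyl)methyl]trideca-2,6,10,12-tetraen-1-ol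
Conditions: i-Bu2AlH (2.5 equiv), CH2Cl2, −78 °C; aq. potassium sodium tartrate
Reagents that add atoms: none
Why: Excess i-Bu2AlH reduces the conjugated ester by 1,2-addition to the Z-allylic alcohol and leaves the silyl diene untouched (DIBAL reduction).

Step 7
Reactants: 15 (2Z,6E,10Z)-2,6-dimethyl-10-[(trimethylsilyl)methyl]trideca-2,6,10,12-tetraen-1-ol; 16 tert-butyl hydroperoxide
Product: 17 {(2S,3R)-2-methyl-3-[(3E,7Z)-3-methyl-7-[(trimethylsilyl)methyl]deca-3,7,9-trien-1-yl]oxiran-2-yl}methanol
Conditions: Ti(OiPr)4 (10 mol%), L-(+)-diethyl tartrate (12 mol%), 4 Å MS, CH2Cl2, −20 °C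
Reagents that add atoms: tert-butyl hydroperoxide, CC(C)(C)OO
Why: Katsuki–Sharpless asymmetric epoxidation: the catalyst from Ti(OiPr)4 and L-(+)-diethyl tartrate epoxidises only the alkene of the allylic alcohol and should deliver oxygen to the face that gives the (2S,3R)-epoxide, which fixes C3 (R) and, after inversion in step 10, C4.

Step 8
Reactants: 17 {(2S,3R)-2-methyl-3-[(3E,7Z)-3-methyl-7-[(trimethylsilyl)methyl]deca-3,7,9-trien-1-yl]oxiran-2-yl}methanol; 18 tert-butyldimethylsilyl chloride
Product: 19 tert-butyl(dimethyl){[(2S,3R)-2-methyl-3-[(3E,7Z)-3-methyl-7-[(trimethylsilyl)methyl]deca-3,7,9-trien-1-yl]oxiran-2-yl]methoxy}silane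
Conditions: imidazole, DMF, 0 → 20 °C
Reagents that add atoms: tert-butyldimethylsilyl chloride, CC(C)(C)[Si](C)(C)Cl
Why: Silylation of the primary hydroxyl removes the only protic group before the borane and the aluminium Lewis acid are used and leaves a non-participating ether next to the epoxide.

Step 9
Reactants: 19 silyl ether of 17; 20 9-borabicyclo[3.3.1]nonane (9-BBN); 21 3-bromofuran-2(5H)-one
Product: 23 3-[(3Z,7E)-10-[(2R,3S)-3-({[tert-butyl(dimethyl)silyl]oxy}methyl)-3-methyloxiran-2-yl]-8-methyl-4-[(trimethylsilyl)methyl]deca-3,7-dien-1-yl]furan-2(5H)-one, via alkylborane 22 (not isolated)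
Conditions: 9-BBN, THF, 0 → 20 °C; then PdCl2(dppf) (5 mol%), AsPh3, K3PO4 (aq.), DMF, 20 °C
Reagents that add atoms: 3-bromofuran-2(5H)-one, O=C1OCC=C1Br
Why: 9-BBN adds only to the monosubstituted terminus of the diene (boron on C12) and leaves the two trisubstituted alkenes, and B-alkyl Suzuki–Miyaura coupling of 22 with the α-bromobutenolide forms the C12–C13 bond and installs the complete lactone.

Step 10
Reactants: 23 epoxy allylsilane butenolide
Product: 24 19-O-TBS-14-deoxyandrographolide, 3-{2-[(1R,4aS,5R,6R,8aS)-5-({[tert-butyl(dimethyl)silyl]oxy}methyl)-6-hydroxy-5,8a-dimethyl-2-methylidenedecahydronaphthalen-1-yl]ethyl}furan-2(5H)-one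
Conditions: MeAlCl2 (3 equiv), CH2Cl2, −78 °C; then Et3N, aq. NaHCO3
Reagents that add atoms: none
Why: MeAlCl2 coordinates the epoxide oxygen and ionisation at the fully substituted C4 is intercepted anti by C5 of the C5=C10 alkene; the resulting C10 tertiary cation is captured by C9 of the allylsilane, and the β-silyl cation at C8 loses the silyl group so that only the C8=C17 exocyclic alkene can form. The closest known reaction type is the epoxide-initiated cation–olefin polycyclization terminated by an allylsilane. Ring A closes by 6-endo opening of the epoxide at C4 (C4–C5 bond) and ring B by 6-endo-trig attack of C9 on C10 (C9–C10 bond), both through chair transition states. C3 is carried over unchanged from the Sharpless epoxide and C4 is set by inversion, which places the Z-derived CH2OTBS axial; C5 and C10 follow from antiperiplanar addition across the E-configured C5=C10 alkene (trans ring fusion, H5 anti to C20), and C9 from the geometry of the C8=C9 alkene (C7 trans to C11), which puts the side chain equatorial. The step needs opening at C4 and not C3 (secured by the tertiary centre), complete bicyclization in preference to a monocyclic olefin or a hydride-shift ketone (secured by the nucleophilic allylsilane held for a chair–chair cascade) and a silent lactone (its C13=C14 alkene is electron-poor and the excess Lewis acid covers its carbonyl).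

Step 11
Reactants: 24 19-O-TBS-14-deoxyandrographolide; 16 tert-butyl hydroperoxide
Product: 25 3-{2-[(1S,3S,4aS,5R,6R,8aS)-5-({[tert-butyl(dimethyl)silyl]oxy}methyl)-3,6-dihydroxy-5,8a-dimethyl-2-methylidenedecahydronaphthalen-1-yl]ethyl}furan-2(5H)-one (axial C7 alcohol)
Conditions: SeO2 (0.3 equiv), CH2Cl2, 0 → 20 °C
Reagents that add atoms: tert-butyl hydroperoxide, CC(C)(C)OO
Why: SeO2-catalysed allylic hydroxylation with tert-butyl hydroperoxide as terminal oxidant (ene reaction then [2,3]-sigmatropic shift) attacks the ring methylene C7 in preference to the hindered methine C9 and should return oxygen axially, giving mainly the 7-epimer of the target alcohol, which steps 12 and 13 correct.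

Step 12
Reactants: 25 axial C7 alcohol
Product: 26 3-{2-[(1S,4aS,5R,6R,8aR)-5-({[tert-butyl(dimethyl)silyl]oxy}methyl)-6-hydroxy-5,8a-dimethyl-2-methylidene-3-oxodecahydronaphthalen-1-yl]ethyl}furan-2(5H)-one
Conditions: MnO2 (excess), CH2Cl2, 20 °C
Reagents that add atoms: none
Why: MnO2 oxidises only the allylic C7 alcohol (both C7 epimers and any enone already formed in step 11 converge) and leaves the C3 hydroxyl alone, giving the conjugated exo-methylene ketone, which is carried on without delay to avoid drift of the alkene into the ring.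

Step 13
Reactants: 26 C7 enone
Product: 27 3-{2-[(1S,3R,4aS,5R,6R,8aS)-5-({[tert-butyl(dimethyl)silyl]oxy}methyl)-3,6-dihydroxy-5,8a-dimethyl-2-methylidenedecahydronaphthalen-1-yl]ethyl}furan-2(5H)-one (equatorial C7 alcohol)
Conditions: NaBH4, CeCl3·7H2O, MeOH, −78 °C
Reagents that add atoms: none
Why: Luche reduction: NaBH4 with CeCl3 adds hydride 1,2 to the enone along the axial trajectory at C7 (syn to the axial hydrogens on C5 and C9), which should give the equatorial C7 alcohol (R), while the butenolide and the exocyclic alkene are not reduced at −78 °C.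

Step 14
Reactants: 27 equatorial C7 alcohol
Product: 28 3-{2-[(1S,3R,4aS,5R,6R,8aS)-3,6-dihydroxy-5-(hydroxymethyl)-5,8a-dimethyl-2-methylidenedecahydronaphthalen-1-yl]ethyl}furan-2(5H)-one (target)
Conditions: HF·pyridine, pyridine/THF, 0 → 20 °C
Reagents that add atoms: none
Why: Fluoride cleavage of the primary tert-butyldimethylsilyl ether with buffered HF·pyridine (desilylation) spares the butenolide and the allylic alcohol and gives the target.

Compound list
1 | 4-pentynal | C#CCCC=O | starting material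
2 | isopropenylmagnesium bromide | CC(=C)[Mg]Br | starting material
3 | (±)-2-methylhept-1-en-6-yn-3-ol | C=C(C)C(O)CCC#C | intermediate
4 | triethyl orthoacetate | CC(OCC)(OCC)OCC | starting material
5 | ketene acetal, 3-[(1-ethoxyethenyl)oxy]-2-methylhept-1-en-6-yne | C=C(OCC)OC(CCC#C)C(C)=C | intermediate (not isolated)
6 | ethyl (4E)-4-methylnon-4-en-8-ynoate | CCOC(=O)CC/C(C)=C/CCC#C | intermediate
7 | (4E)-4-methylnon-4-en-8-ynal | O=CCC/C(C)=C/CCC#C | intermediate
8 | ethyl 2-[bis(2,2,2-trifluoroethoxy)phosphoryl]propanoate | CCOC(=O)C(C)P(=O)(OCC(F)(F)F)OCC(F)(F)F | starting material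
9 | ethyl (2Z,6E)-2,6-dimethylundeca-2,6-dien-10-ynoate | CCOC(=O)/C(C)=C\CC/C(C)=C/CCC#C | intermediate
10 | (trimethylsilyl)methylmagnesium chloride | C[Si](C)(C)C[Mg]Cl | starting material
11 | vinyl bromide | C=CBr | starting material
12 | alkenylcopper (copper on C9, cis to CH2SiMe3) | CCOC(=O)/C(C)=C\CC/C(C)=C/CC/C(C[Si](C)(C)C)=C/[Cu] | intermediate (not isolated)
13 | alkenylzinc bromide (zinc on C9, cis to CH2SiMe3) | CCOC(=O)/C(C)=C\CC/C(C)=C/CC/C(C[Si](C)(C)C)=C/[Zn]Br | intermediate (not isolated)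
14 | ethyl (2Z,6E,10Z)-2,6-dimethyl-10-[(trimethylsilyl)methyl]trideca-2,6,10,12-tetraenoate | CCOC(=O)/C(C)=C\CC/C(C)=C/CC/C(C[Si](C)(C)C)=C/C=C | intermediate
15 | (2Z,6E,10Z)-2,6-dimethyl-10-[(trimethylsilyl)methyl]trideca-2,6,10,12-tetraen-1-ol | OC/C(C)=C\CC/C(C)=C/CC/C(C[Si](C)(C)C)=C/C=C | intermediate
16 | tert-butyl hydroperoxide | CC(C)(C)OO | starting material
17 | {(2S,3R)-2-methyl-3-[(3E,7Z)-3-methyl-7-[(trimethylsilyl)methyl]deca-3,7,9-trien-1-yl]oxiran-2-yl}methanol | OC[C@]1(C)O[C@@H]1CC/C(C)=C/CC/C(C[Si](C)(C)C)=C/C=C | intermediate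
18 | tert-butyldimethylsilyl chloride | CC(C)(C)[Si](C)(C)Cl | starting material
19 | tert-butyl(dimethyl){[(2S,3R)-2-methyl-3-[(3E,7Z)-3-methyl-7-[(trimethylsilyl)methyl]deca-3,7,9-trien-1-yl]oxiran-2-yl]methoxy}silane | CC(C)(C)[Si](C)(C)OC[C@]1(C)O[C@@H]1CC/C(C)=C/CC/C(C[Si](C)(C)C)=C/C=C | intermediate
20 | 9-borabicyclo[3.3.1]nonane | B1C2CCCC1CCC2 | starting material
21 | 3-bromofuran-2(5H)-one | O=C1OCC=C1Br | starting material
22 | alkylborane, B-alkyl-9-BBN adduct of 19 with boron on C12 | CC(C)(C)[Si](C)(C)OC[C@]1(C)O[C@@H]1CC/C(C)=C/CC/C(C[Si](C)(C)C)=C/CCB1C2CCCC1CCC2 | intermediate (not isolated)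
23 | 3-[(3Z,7E)-10-[(2R,3S)-3-({[tert-butyl(dimethyl)silyl]oxy}methyl)-3-methyloxiran-2-yl]-8-methyl-4-[(trimethylsilyl)methyl]deca-3,7-dien-1-yl]furan-2(5H)-one | CC(C)(C)[Si](C)(C)OC[C@]1(C)O[C@@H]1CC/C(C)=C/CC/C(C[Si](C)(C)C)=C/CCC1=CCOC1=O | intermediate
24 | 19-O-TBS-14-deoxyandrographolide, (1R,4aS,5R,6R,8aS) | C=C1CC[C@@H]2[C@](C)(CO[Si](C)(C)C(C)(C)C)[C@H](O)CC[C@@]2(C)[C@@H]1CCC1=CCOC1=O | intermediate
25 | 19-O-TBS-7-epi alcohol (axial C7–OH), (1S,3S,4aS,5R,6R,8aS) | C=C1[C@@H](O)C[C@@H]2[C@](C)(CO[Si](C)(C)C(C)(C)C)[C@H](O)CC[C@@]2(C)[C@@H]1CCC1=CCOC1=O | intermediate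
26 | 19-O-TBS-7-oxo-14-deoxyandrographolide, (1S,4aS,5R,6R,8aR) | C=C1C(=O)C[C@@H]2[C@](C)(CO[Si](C)(C)C(C)(C)C)[C@H](O)CC[C@@]2(C)[C@@H]1CCC1=CCOC1=O | intermediate
27 | 19-O-TBS ether of the target (equatorial C7–OH), (1S,3R,4aS,5R,6R,8aS) | C=C1[C@H](O)C[C@@H]2[C@](C)(CO[Si](C)(C)C(C)(C)C)[C@H](O)CC[C@@]2(C)[C@@H]1CCC1=CCOC1=O | intermediate
28 | 3-{2-[(1S,3R,4aS,5R,6R,8aS)-3,6-dihydroxy-5-(hydroxymethyl)-5,8a-dimethyl-2-methylidenedecahydronaphthalen-1-yl]ethyl}furan-2(5H)-one | C=C1[C@H](O)C[C@@H]2[C@](C)(CO)[C@H](O)CC[C@@]2(C)[C@@H]1CCC1=CCOC1=O | target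

Total step count: 14
Longest linear sequence: 14 steps (1 → 28)

Steps most likely to fail

Step 10. The Lewis acid may be tied up by the lactone carbonyl so that the cascade stalls after ring A. The ionised epoxide may also rearrange by hydride shift, or the allylsilane may be protodesilylated before it traps the C10 cation. The fallback changes the order of events so that the cascade runs without the lactone. It sets out from 19: MeAlCl2 in CH2Cl2 at −78 °C should trigger the same bicyclization, now terminated by the 2-(silylmethyl)diene, which can reach C10 through a six-membered chair only by C9. Loss of silicon leaves the C8=C17 methylene and a vinyl group on C9, giving (1R,2R,4aR,5R,8aS)-1-({[tert-butyl(dimethyl)silyl]oxy}methyl)-5-ethenyl-1,4a-dimethyl-6-methylidenedecahydronaphthalen-2-ol F1. Hydroboration of the monosubstituted vinyl group with excess 9-BBN (the exocyclic methylene is shielded by C20 and the C9 substituent) gives the B-alkyl-9-BBN adduct F2. Suzuki–Miyaura coupling of F2 with 21 under the conditions of step 9 comes back to the route at 24.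

Step 5. Transfer of the silylmethyl group from copper to the alkyne may be slow, the alkyne C–H may be metalated instead, or regiocontrol of the addition may be incomplete. The fallback is a haloboration and double cross-coupling sequence that sets out from 9. Syn bromoboration with B-bromo-9-borabicyclo[3.3.1]nonane (CH2Cl2, 0 °C) puts bromine on C8 and boron on C9, giving ethyl (2Z,6E,10Z)-11-(9-borabicyclo[3.3.1]nonan-9-yl)-10-bromo-2,6-dimethylundeca-2,6,10-trienoate F3. Negishi coupling of the C–Br bond with Me3SiCH2ZnCl and Pd(PPh3)4 gives ethyl (2Z,6E,10Z)-11-(9-borabicyclo[3.3.1]nonan-9-yl)-2,6-dimethyl-10-[(trimethylsilyl)methyl]undeca-2,6,10-trienoate F4. Addition of aqueous NaOH and 11 then couples the C–B bond (Suzuki–Miyaura) with retention and comes back to the route at 14.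

Step 9. Hydroboration may not discriminate fully between the diene terminus and the allylsilane alkene, and the base-sensitive bromolactone may decompose or the borane may protodeboronate before transmetalation. The fallback builds the butenolide by enolate alkylation instead of cross-coupling and sets out from 19. The borane 22 is oxidised (H2O2, NaOH) to (3Z,7E)-10-[(2R,3S)-3-({[tert-butyl(dimethyl)silyl]oxy}methyl)-3-methyloxiran-2-yl]-8-methyl-4-[(trimethylsilyl)methyl]deca-3,7-dien-1-ol F5. Appel-type iodination (I2, PPh3, imidazole) gives tert-butyl{[(2S,3R)-3-[(3E,7Z)-10-iodo-3-methyl-7-[(trimethylsilyl)methyl]deca-3,7-dien-1-yl]-2-methyloxiran-2-yl]methoxy}dimethylsilane F6. Alkylation of the lithium enolate of 3-(phenylsulfanyl)oxolan-2-one (LiN(i-Pr)2, THF/HMPA) gives the 3-alkyl-3-(phenylsulfanyl)oxolan-2-one F7. Oxidation at sulfur (m-CPBA, −78 °C) gives the 3-alkyl-3-(benzenesulfinyl)oxolan-2-one F8, and thermal syn elimination (toluene, 110 °C) comes back to the route at 23.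

Further compounds
F1 | step 10 | (1R,2R,4aR,5R,8aS)-1-({[tert-butyl(dimethyl)silyl]oxy}methyl)-5-ethenyl-1,4a-dimethyl-6-methylidenedecahydronaphthalen-2-ol | C=C1CC[C@@H]2[C@](C)(CO[Si](C)(C)C(C)(C)C)[C@H](O)CC[C@@]2(C)[C@@H]1C=C
F2 | step 10 | B-alkyl-9-BBN adduct of F1 (boron on C12) | C=C1CC[C@@H]2[C@](C)(CO[Si](C)(C)C(C)(C)C)[C@H](O)CC[C@@]2(C)[C@@H]1CCB1C2CCCC1CCC2
F3 | step 5 | ethyl (2Z,6E,10Z)-11-(9-borabicyclo[3.3.1]nonan-9-yl)-10-bromo-2,6-dimethylundeca-2,6,10-trienoate | CCOC(=O)/C(C)=C\CC/C(C)=C/CC/C(Br)=C/B1C2CCCC1CCC2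
F4 | step 5 | ethyl (2Z,6E,10Z)-11-(9-borabicyclo[3.3.1]nonan-9-yl)-2,6-dimethyl-10-[(trimethylsilyl)methyl]undeca-2,6,10-trienoate | CCOC(=O)/C(C)=C\CC/C(C)=C/CC/C(C[Si](C)(C)C)=C/B1C2CCCC1CCC2
F5 | step 9 | (3Z,7E)-10-[(2R,3S)-3-({[tert-butyl(dimethyl)silyl]oxy}methyl)-3-methyloxiran-2-yl]-8-methyl-4-[(trimethylsilyl)methyl]deca-3,7-dien-1-ol | CC(C)(C)[Si](C)(C)OC[C@]1(C)O[C@@H]1CC/C(C)=C/CC/C(C[Si](C)(C)C)=C/CCO
F6 | step 9 | tert-butyl{[(2S,3R)-3-[(3E,7Z)-10-iodo-3-methyl-7-[(trimethylsilyl)methyl]deca-3,7-dien-1-yl]-2-methyloxiran-2-yl]methoxy}dimethylsilane | CC(C)(C)[Si](C)(C)OC[C@]1(C)O[C@@H]1CC/C(C)=C/CC/C(C[Si](C)(C)C)=C/CCI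
F7 | step 9 | 3-alkyl-3-(phenylsulfanyl)oxolan-2-one from F6 (both epimers at the lactone α-carbon) | CC(C)(C)[Si](C)(C)OC[C@]1(C)O[C@@H]1CC/C(C)=C/CC/C(C[Si](C)(C)C)=C/CCC1(Sc2ccccc2)CCOC1=O
F8 | step 9 | 3-alkyl-3-(benzenesulfinyl)oxolan-2-one from F7 (mixture of diastereomers) | CC(C)(C)[Si](C)(C)OC[C@]1(C)O[C@@H]1CC/C(C)=C/CC/C(C[Si](C)(C)C)=C/CCC1(S(=O)c2ccccc2)CCOC1=O
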